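**Retrosynthetic overview**

- The feature the route rests on is ring A of unit 2 (C4a''–C8a''), a 1,3,5-trioxygenated benzene that carries ring B of unit 1 on C8'' (bond C3'–C8'') and in which only the C8a'' oxygen may become the ring oxygen O1''. Unit 1 is the isoflavone joined through C3' (plain and single-primed locants), unit 2 the one joined through C8'' (double- and triple-primed locants).
- Late disconnections: the (M) axis by resolution of the racemate; six aryl ether cleavages; ring C of unit 2 (O1''–C2'' and C2''–C3'') from a deoxybenzoin; C4a''–C4'' by Friedel–Crafts acylation ortho to the single free phenol.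
- Key disconnection: ring A of unit 2 is opened across C8''–C8a'', C6''–C7'' and C4a''–C8a'' into an aryl ynol ether (triple bond on C3') and 3-ethoxycyclobutenone (Danheiser benzannulation). The crowded C3'–C8'' bond is therefore only an aryl–alkyne bond.
- The ynol ether comes from a bromo isoflavone by Negishi alkynylation; the bromo isoflavone comes from 3-bromo-4-methoxyphenylacetic acid and 3,5-dimethoxyphenol.
- Order of ring formation: ring C of unit 1 (step 1), ring A of unit 2 (step 3), ring C of unit 2 (step 5); the other four benzene rings are bought.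

Key step: step 3

Assumption: the C3'–C8'' axis (ortho groups 4'-OH, 7''-OH and O1'') is taken to be configurationally stable at room temperature, as the existence of a defined (M)-form implies. SMILES has no descriptor for this axis, so the SMILES of axially chiral compounds are constitutional and the descriptor is carried by the name.

Assumption: 3-ethoxycyclobut-2-en-1-one is bought; it is also available in one operation from ketene and ethoxyacetylene.

**Route**

Step 1
Reactants: 1 3-bromo-4-methoxyphenylacetic acid; 2 3,5-dimethoxyphenol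
Product: 5 3-(3-bromo-4-methoxyphenyl)-5,7-dimethoxy-4H-chromen-4-one, via deoxybenzoin 3 (not isolated), via enaminone 4 (not isolated)
Conditions: BF3·OEt2 (neat, as solvent), 85 °C; then DMF, MsCl, 50 → 90 °C; aq. NaOAc work-up
Reagents that add atoms: N,N-dimethylformamide, CN(C)C=O
Why: BF3-mediated Friedel–Crafts acylation of the phloroglucinol ether goes ortho to the free hydroxyl (chelated ketone 3), and C-formylation of the activated methylene by the iminium salt from DMF and MsCl, then 6-endo ring closure with loss of Me2NH (through 4), should give the chromone in the same pot, as in the established one-pot deoxybenzoin isoflavone synthesis; no stereocenter is formed.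

Step 2
Reactants: 5 3-(3-bromo-4-methoxyphenyl)-5,7-dimethoxy-4H-chromen-4-one; 6 ethoxyacetylene
Product: 9 3-[3-(ethoxyethynyl)-4-methoxyphenyl]-5,7-dimethoxy-4H-chromen-4-one, via lithium ethoxyacetylide 7 (not isolated), via ethoxyethynylzinc chloride 8 (not isolated)
Conditions: 6, n-BuLi, THF, −78 °C; ZnCl2, −78 → 0 °C; then 5, Pd(P(t-Bu)3)2 (zerovalent palladium, 3 mol %), THF, rt → 40 °C; aq. NaHCO3 work-up, Et3N-deactivated silica
Reagents that add atoms: none
Why: Negishi alkynylation, in which the alkynylzinc chloride 8 (EtOC≡CZnCl, from lithiation of 6 and transmetalation) is too weak a nucleophile to attack the chromone but should transmetalate readily to the arylpalladium bromide that the electron-rich Pd(P(t-Bu)3)2 catalyst forms near room temperature, where the heat- and acid-sensitive ynol ether survives.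

Step 3
Reactants: 9 3-[3-(ethoxyethynyl)-4-methoxyphenyl]-5,7-dimethoxy-4H-chromen-4-one; 10 3-ethoxycyclobut-2-en-1-one
Product: 15 3-[3-(2,4-diethoxy-6-hydroxyphenyl)-4-methoxyphenyl]-5,7-dimethoxy-4H-chromen-4-one, via vinylketene 11 (not isolated), via vinylcyclobutenone 12 (not isolated), via dienylketene 13 (not isolated), via cyclohexadienone 14 (not isolated)
Conditions: toluene (degassed, 0.05 M in 9), 90 °C, slow addition of 10 (1.3 equiv), argon
Reagents that add atoms: none
Why: Thermal 4π-electrocyclic opening of 10 should give vinylketene 11, whose ketene C=C adds [2+2] to the electron-rich triple bond of 9 to give the 4-vinylcyclobutenone 12; a second, reversible 4π opening gives dienylketene 13, which closes by 6π electrocyclization to dienone 14 and tautomerizes to phenol 15. This is the Danheiser benzannulation, and the closest known cases are the resorcinol ether syntheses from cyclobutenones and alkoxy- or siloxyalkynes. Ring A of unit 2 closes in the 6π-electrocyclic (disrotatory) mode, forming C4a''–C8a'' after the cycloaddition has formed C8''–C8a'' and C6''–C7''. No stereocenter is created, and the C3'–C8'' axis arises unresolved and stays racemic until step 7. The step needs a single regiochemistry in the [2+2] event, and the polarization of the ynol ether secures it: its nucleophilic aryl-bearing carbon bonds to the electrophilic ketene carbonyl carbon, so ring B ends up between the new free hydroxyl on C8a'' and the alkyne-derived ethoxy group on C7''. Slow addition of 10 keeps the ketene concentration low, which should limit ketene dimerization and O-acylation of the product phenol.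

Step 4
Reactants: 15 3-[3-(2,4-diethoxy-6-hydroxyphenyl)-4-methoxyphenyl]-5,7-dimethoxy-4H-chromen-4-one; 16 4-methoxyphenylacetic acid
Product: 17 3-(3-{4,6-diethoxy-2-hydroxy-3-[(4-methoxyphenyl)acetyl]phenyl}-4-methoxyphenyl)-5,7-dimethoxy-4H-chromen-4-one
Conditions: BF3·OEt2 (neat, as solvent), 75 °C; aq. NaOAc work-up
Reagents that add atoms: none
Why: Friedel–Crafts acylation of the phloroglucinol-type ring, which is far more nucleophilic than the carbonyl-deactivated ring A of unit 1 or ring B, should be steered by the free C8a'' hydroxyl (O-acylation and Fries shift, chelated product) to its only free ortho position C4a''; no stereocenter is formed.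

Step 5
Reactants: 17 3-(3-{4,6-diethoxy-2-hydroxy-3-[(4-methoxyphenyl)acetyl]phenyl}-4-methoxyphenyl)-5,7-dimethoxy-4H-chromen-4-one
Product: 19 5,7-diethoxy-8-[5-(5,7-dimethoxy-4-oxo-4H-chromen-3-yl)-2-methoxyphenyl]-3-(4-methoxyphenyl)-4H-chromen-4-one, via enaminone 18 (not isolated)
Conditions: Me2NCH(OMe)2, toluene, 90 °C
Reagents that add atoms: N,N-dimethylformamide dimethyl acetal, COC(OC)N(C)C
Why: Condensation of the activated methylene with the amide acetal gives enaminone 18, and the only free hydroxyl (on C8a'') should close ring C of unit 2 by 6-endo-trig addition–elimination with loss of Me2NH, the standard deoxybenzoin-to-isoflavone closure, on one side only because C5'' and C7'' carry ethers.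

Step 6
Reactants: 19 5,7-diethoxy-8-[5-(5,7-dimethoxy-4-oxo-4H-chromen-3-yl)-2-methoxyphenyl]-3-(4-methoxyphenyl)-4H-chromen-4-one
Product: 20 rac-bisoflavolin D (8-[5-(5,7-dihydroxy-4-oxo-4H-chromen-3-yl)-2-hydroxyphenyl]-5,7-dihydroxy-3-(4-hydroxyphenyl)-4H-chromen-4-one)
Conditions: BBr3 (excess), CH2Cl2, −78 °C → rt, then 40 °C; MeOH, then H2O
Reagents that add atoms: none
Why: Lewis-acid ether cleavage with BBr3 should remove the four methyl and two ethyl aryl ethers by bromide attack on the boron-complexed ethers, the peri ethers at C5 and C5'' going first through chelation to the carbonyls, while the chromone rings and the biaryl bond are inert to the reagent.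

Step 7
Reactants: 20 rac-bisoflavolin D
Product: 21 (M)-bisoflavolin D
Conditions: preparative HPLC, amylose tris(3,5-dimethylphenylcarbamate) chiral stationary phase, hexane/EtOH/TFA, 15 °C
Reagents that add atoms: none
Why: Chromatographic resolution of the racemate, in which the two atropisomers form diastereomeric adsorbates on the polysaccharide carbamate phase and elute apart, so the axis is fixed by separation and not by synthesis; the (M)-fraction is to be assigned by electronic circular dichroism against the calculated spectrum, and the (P)-fraction can be racemized by heating and resolved again.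

**Compound list**

1 | 3-bromo-4-methoxyphenylacetic acid | COc1ccc(CC(=O)O)cc1Br | starting material
2 | 3,5-dimethoxyphenol | COc1cc(O)cc(OC)c1 | starting material
3 | 2-(3-bromo-4-methoxyphenyl)-1-(2-hydroxy-4,6-dimethoxyphenyl)ethan-1-one | COc1cc(O)c(C(=O)Cc2ccc(OC)c(Br)c2)c(OC)c1 | intermediate
4 | (2E)-2-(3-bromo-4-methoxyphenyl)-3-(dimethylamino)-1-(2-hydroxy-4,6-dimethoxyphenyl)prop-2-en-1-one | COc1cc(O)c(C(=O)/C(=C/N(C)C)c2ccc(OC)c(Br)c2)c(OC)c1 | intermediate
5 | 3-(3-bromo-4-methoxyphenyl)-5,7-dimethoxy-4H-chromen-4-one | COc1cc(OC)c2c(=O)c(-c3ccc(OC)c(Br)c3)coc2c1 | intermediate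
6 | ethoxyacetylene | CCOC#C | starting material
7 | lithium ethoxyacetylide | CCOC#C[Li] | intermediate
8 | (ethoxyethynyl)zinc chloride | CCOC#C[Zn]Cl | intermediate
9 | 3-[3-(ethoxyethynyl)-4-methoxyphenyl]-5,7-dimethoxy-4H-chromen-4-one | CCOC#Cc1cc(-c2coc3cc(OC)cc(OC)c3c2=O)ccc1OC | intermediate
10 | 3-ethoxycyclobut-2-en-1-one | CCOC1=CC(=O)C1 | starting material
11 | 3-ethoxybuta-1,3-dien-1-one | C=C(OCC)C=C=O | intermediate
12 | rac-3-{3-[2-ethoxy-3-(1-ethoxyethenyl)-4-oxocyclobut-1-en-1-yl]-4-methoxyphenyl}-5,7-dimethoxy-4H-chromen-4-one | O=C1C(c2cc(-c3coc4cc(OC)cc(OC)c4c3=O)ccc2OC)=C(OCC)C1C(=C)OCC | intermediate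
13 | (3E)-2-[5-(5,7-dimethoxy-4-oxo-4H-chromen-3-yl)-2-methoxyphenyl]-3,5-diethoxyhexa-1,3,5-trien-1-one (C2 and C5 cis about C3=C4) | O=C=C(c1cc(-c2coc3cc(OC)cc(OC)c3c2=O)ccc1OC)/C(OCC)=C\C(OCC)=C | intermediate
14 | 3-[3-(2,4-diethoxy-6-oxocyclohexa-1,3-dien-1-yl)-4-methoxyphenyl]-5,7-dimethoxy-4H-chromen-4-one | O=C1CC(OCC)=CC(OCC)=C1c1cc(-c2coc3cc(OC)cc(OC)c3c2=O)ccc1OC | intermediate
15 | 3-[3-(2,4-diethoxy-6-hydroxyphenyl)-4-methoxyphenyl]-5,7-dimethoxy-4H-chromen-4-one (racemic axis) | CCOc1cc(O)c(-c2cc(-c3coc4cc(OC)cc(OC)c4c3=O)ccc2OC)c(OCC)c1 | intermediate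
16 | 4-methoxyphenylacetic acid | COc1ccc(CC(=O)O)cc1 | starting material
17 | 3-(3-{4,6-diethoxy-2-hydroxy-3-[(4-methoxyphenyl)acetyl]phenyl}-4-methoxyphenyl)-5,7-dimethoxy-4H-chromen-4-one (racemic axis) | CCOc1cc(OCC)c(C(=O)Cc2ccc(OC)cc2)c(O)c1-c1cc(-c2coc3cc(OC)cc(OC)c3c2=O)ccc1OC | intermediate
18 | 3-(3-{4,6-diethoxy-3-[(2E)-3-(dimethylamino)-2-(4-methoxyphenyl)prop-2-enoyl]-2-hydroxyphenyl}-4-methoxyphenyl)-5,7-dimethoxy-4H-chromen-4-one (racemic axis) | CCOc1cc(OCC)c(C(=O)/C(=C/N(C)C)c2ccc(OC)cc2)c(O)c1-c1cc(-c2coc3cc(OC)cc(OC)c3c2=O)ccc1OC | intermediate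
19 | 5,7-diethoxy-8-[5-(5,7-dimethoxy-4-oxo-4H-chromen-3-yl)-2-methoxyphenyl]-3-(4-methoxyphenyl)-4H-chromen-4-one (racemic axis) | O=c1c(-c2ccc(OC)c(-c3c(OCC)cc(OCC)c4c(=O)c(-c5ccc(OC)cc5)coc34)c2)coc2cc(OC)cc(OC)c12 | intermediate
20 | rac-bisoflavolin D (racemic at the C3'–C8'' axis) | O=c1c(-c2ccc(O)c(-c3c(O)cc(O)c4c(=O)c(-c5ccc(O)cc5)coc34)c2)coc2cc(O)cc(O)c12 | intermediate
21 | (M)-bisoflavolin D ((M) at the C3'–C8'' axis) | O=c1c(-c2ccc(O)c(-c3c(O)cc(O)c4c(=O)c(-c5ccc(O)cc5)coc34)c2)coc2cc(O)cc(O)c12 | target

**Step count**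

Total step count: 7 (six reactions and one resolution). Longest linear sequence: 7 steps (1 and 2 to 21).

**Steps most likely to fail**

Step 3. The ring opening of the donor-stabilized cyclobutenone 10 may be too slow below the temperature at which the ethyl ynol ether 9 loses ethylene by retro-ene fragmentation, and the vinylketene may dimerize or acylate the product phenol before the alkyne traps it. The fallback sets out from 9 and comes back to the route at 15, generating the same vinylketene 11 at room temperature by 1,4-dehydrochlorination. Commercial ethyl (E)-3-ethoxybut-2-enoate is saponified (NaOH, aq. EtOH, then cold dilute HCl) to (E)-3-ethoxybut-2-enoic acid F1. (COCl)2 and catalytic DMF in CH2Cl2 at 0 °C convert F1 into (E)-3-ethoxybut-2-enoyl chloride F2. Slow addition of F2 to 9 and Et3N in CH2Cl2 at 0 °C → rt should give 11 by γ-deprotonation of the acylammonium salt, which 9 traps in the flask as 12. Gentle warming (about 60 °C) then carries 12 through 13 and 14 to 15.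

Step 2. Oxidative addition into the electron-rich, ortho-methoxy aryl bromide may be slow, so that the zinc acetylide degrades or the mixture has to be heated, and the acid-labile ynol ether may hydrate to the arylacetic ester during work-up or chromatography. The fallback sets out from 16 and 2 and comes back at 9, using a more reactive carbon–iodine bond. 16 is iodinated ortho to the methoxy group (NIS, catalytic TFA, MeCN) to 3-iodo-4-methoxyphenylacetic acid F3. The one-pot annulation of step 1 with 2 (BF3·OEt2, then DMF and MsCl) then passes through the iodo deoxybenzoin 2-(3-iodo-4-methoxyphenyl)-1-(2-hydroxy-4,6-dimethoxyphenyl)ethan-1-one F4 and the iodo enaminone (2E)-3-(dimethylamino)-1-(2-hydroxy-4,6-dimethoxyphenyl)-2-(3-iodo-4-methoxyphenyl)prop-2-en-1-one F5 to 3-(3-iodo-4-methoxyphenyl)-5,7-dimethoxy-4H-chromen-4-one F6. F6 should couple with 8 under Pd(PPh3)4 (zerovalent palladium) in THF at room temperature, the classical conditions for aryl iodides, to give 9.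

Step 4. Acylation may go to C6'' between the two ethoxy groups instead of C4a'', and hot BF3·OEt2 may cleave the ethoxy group ortho to the new ketone, which would let ring C of unit 2 close on the wrong side. The fallback sets out from 15 and comes back at 19; it brings in a small acyl group at room temperature and attaches ring B of unit 2 by cross-coupling. 15 is acetylated with Ac2O and BF3·OEt2 in CH2Cl2 at room temperature (O-acetylation, then Fries shift to the only free ortho position, favored by chelation of the product ketone) to 3-[3-(3-acetyl-4,6-diethoxy-2-hydroxyphenyl)-4-methoxyphenyl]-5,7-dimethoxy-4H-chromen-4-one F7. Me2NCH(OMe)2 in toluene at 80 °C gives the enaminone 3-(3-{3-[(2E)-3-(dimethylamino)prop-2-enoyl]-4,6-diethoxy-2-hydroxyphenyl}-4-methoxyphenyl)-5,7-dimethoxy-4H-chromen-4-one F8. I2 in CHCl3 at room temperature cyclizes F8 to 5,7-diethoxy-3-iodo-8-[5-(5,7-dimethoxy-4-oxo-4H-chromen-3-yl)-2-methoxyphenyl]-4H-chromen-4-one F9. Suzuki–Miyaura coupling of F9 with 4-methoxyphenylboronic acid (Pd(PPh3)4 (zerovalent palladium), Na2CO3, DME/H2O, 80 °C) should give 19.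

**Further compounds**

F1 | step 3 | (E)-3-ethoxybut-2-enoic acid | CCO/C(C)=C/C(=O)O
F2 | step 3 | (E)-3-ethoxybut-2-enoyl chloride | CCO/C(C)=C/C(=O)Cl
F3 | step 2 | 3-iodo-4-methoxyphenylacetic acid | COc1ccc(CC(=O)O)cc1I
F4 | step 2 | 2-(3-iodo-4-methoxyphenyl)-1-(2-hydroxy-4,6-dimethoxyphenyl)ethan-1-one | COc1cc(O)c(C(=O)Cc2ccc(OC)c(I)c2)c(OC)c1
F5 | step 2 | (2E)-3-(dimethylamino)-1-(2-hydroxy-4,6-dimethoxyphenyl)-2-(3-iodo-4-methoxyphenyl)prop-2-en-1-one | COc1cc(O)c(C(=O)/C(=C/N(C)C)c2ccc(OC)c(I)c2)c(OC)c1
F6 | step 2 | 3-(3-iodo-4-methoxyphenyl)-5,7-dimethoxy-4H-chromen-4-one | COc1cc(OC)c2c(=O)c(-c3ccc(OC)c(I)c3)coc2c1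
F7 | step 4 | 3-[3-(3-acetyl-4,6-diethoxy-2-hydroxyphenyl)-4-methoxyphenyl]-5,7-dimethoxy-4H-chromen-4-one (racemic axis) | CCOc1cc(OCC)c(C(C)=O)c(O)c1-c1cc(-c2coc3cc(OC)cc(OC)c3c2=O)ccc1OC
F8 | step 4 | 3-(3-{3-[(2E)-3-(dimethylamino)prop-2-enoyl]-4,6-diethoxy-2-hydroxyphenyl}-4-methoxyphenyl)-5,7-dimethoxy-4H-chromen-4-one (racemic axis) | CCOc1cc(OCC)c(C(=O)/C=C/N(C)C)c(O)c1-c1cc(-c2coc3cc(OC)cc(OC)c3c2=O)ccc1OC
F9 | step 4 | 5,7-diethoxy-3-iodo-8-[5-(5,7-dimethoxy-4-oxo-4H-chromen-3-yl)-2-methoxyphenyl]-4H-chromen-4-one (racemic axis) | O=c1c(I)coc2c1c(OCC)cc(OCC)c2-c1cc(-c2coc3cc(OC)cc(OC)c3c2=O)ccc1OC
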